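This flask makes target from substrate and keeps consuming it, so late in the run the target present is what remains of a stock in transit.

    dissolved gas ⇌ dormant form (K1 = 7.0, k1 = 4.7 × 10⁻⁴ s⁻¹)
    substrate + target → side product (k2 = 1.4 × 10⁻⁴ L mol⁻¹ s⁻¹)
    substrate + dissolved gas → target (k3 = 0.0013 L mol⁻¹ s⁻¹)
    gas phase ⇌ dissolved gas, rate k4*(csat - [dissolved gas]) (k4 = 0.068 s⁻¹, csat = 130 mM)
    dissolved gas + target → over-reacted product (k5 = 0.0028 L mol⁻¹ s⁻¹)

substrate 1.5 M; gas phase 130 mM (held); time 2.0 h

* amount of target at 2.0 h, in percent of the substrate charged
* the change that raises the amount of target at 2.0 h, in percent of the substrate charged most ("none" if none brings more than 2 percentage points) (violet / grey / none)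
* amount of target at 2.0 h, in percent of the substrate charged, after violet

- percent here means substrate units held: one side product counts as two
- at the start none of the gas is dissolved
- run time (flask): 2.0 h

My reckoning starts with the fast step, gas transfer. Its coefficient is 0.068 s⁻¹, while substrate at its charge and the passage to dormant form together remove dissolved gas at 0.00242 s⁻¹. Transfer is far faster, so once gas has begun to dissolve from its empty start, the balance of the two, with substrate at its charge, holds dissolved gas at 96.6% of saturation. I therefore set its concentration c equal to the saturation value.

Target formation is then pseudo-first-order, with a = 0.608 h⁻¹ (the constant of substrate + dissolved gas, times c). Target is lost by over-reaction and by the side reaction, whose rate follows substrate. Substrate decaying at a averages Ā = 0.868 M over the run, which gives a loss constant b = 1.75 h⁻¹. Substrate lost to side product is left out of a.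

At 2.0 h this gives 14.2%. This is the transit yield Y = a/(b − a) × (exp(−at) − exp(−bt)), the share of the charge standing as target at time t.

Violet doubles c, so a becomes 1.22 h⁻¹, Ā becomes 0.562 M, b becomes 2.90 h⁻¹, and Y falls to 6.11%. Grey lifts that same balance, with substrate at its charge, to 98.3% of saturation. Scaled on violet's loss, that moves Y by about 0.14 percentage points, less than the 2 points required. My choice is therefore none.

The forecast gives 13.6% (12.8% to 14.4%), 5.8% after violet (5.2% to 6.5%) and none as best change, slightly lower than my figures, noting that “Grey raises dissolved gas by under 2%, changing target by well under 2 points”.

The simulated flask holds 13.9% target, against Y of 14.2%, and 5.98% after violet, against 6.11%. Violet changes target by −7.9 points and grey by −0.13 points, so the best change is none. Dissolved gas in the flask stands at 0.127 M at 2.00 h. For the same flask left until 3.0 h, a stays put, Ā becomes 0.689 M and b becomes 1.66 h⁻¹, so Y gives 8.94%. That neighbour holds 8.60%.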